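**Plan**

- Retrosynthesis: after removal of the silyl group from O2', the target is cut at C5–C1' (ring A carbon to the side-chain carbinol carbon), which gives the C5 bromide of the intact dihydrobenzofuran and an O-silylated (R)-lactaldehyde. The bromide is then cut at O1–C2 (benzylic ether) and at C3–C3a (aryl–carbon bond next to a ketone).
- Enabling feature: C1' is a secondary benzylic carbinol on C5 of ring A, para to the ring oxygen O1, and its neighbour C2' carries the OH, CH3 and H of (R)-lactic acid. C5 can therefore act as an aryl nucleophile toward a three-carbon chiral-pool aldehyde.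
- Forward order: a ring A iodide that already carries the bromine of the future C5 is joined to 3',4'-dimethoxypropiophenone by enolate arylation (C3–C3a). The ketone is reduced, acid closes the dihydrofuran ring (O1–C2), the side chain is attached last at C5, and the silyl group is removed.
- Stereochemistry: C3 comes from a ruthenium-catalysed dynamic kinetic resolution (catalyst control). C2 follows from C3 by trans ring closure under thermodynamic control. C2' comes from methyl (R)-lactate, and C1' from C2' by Felkin–Anh 1,2-induction.

Key step: step 8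

Assumption: the (S,S)-TsDPEN ruthenium catalyst is taken to give the (1S) carbinol, as it does with simple aryl alkyl ketones, and enolisation of the doubly benzylic ketone in the amine-rich formate medium is taken to be fast compared with hydride transfer.

**Route**

Step 1
Reactants: 1 4-bromo-2-methoxyphenol
Product: 2 4-bromo-2-iodo-6-methoxyphenol
Conditions: NIS, TsOH·H2O (cat.), MeCN, 0 °C to rt
Reagents that add atoms: N-iodosuccinimide, O=C1CCC(=O)N1I
Why: Electrophilic aromatic iodination is directed by the free hydroxyl group, whose para position is blocked by bromine, so iodine should enter the only open ortho position, as is usual for 4-substituted guaiacols.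

Step 2
Reactants: 2 4-bromo-2-iodo-6-methoxyphenol
Product: 3 5-bromo-1-iodo-3-methoxy-2-(methoxymethoxy)benzene
Conditions: MOMCl, i-Pr2NEt, CH2Cl2, 0 °C to rt
Reagents that add atoms: chloromethyl methyl ether, COCCl
Why: O-Alkylation of the phenol with the chloromethyl ether gives an acetal that tolerates the alkoxide base and the reducing medium of the next two steps and is cleaved later by the same acid that closes the ring.

Step 3
Reactants: 3 5-bromo-1-iodo-3-methoxy-2-(methoxymethoxy)benzene; 4 1-(3,4-dimethoxyphenyl)propan-1-one
Product: 5 racemic 2-[5-bromo-3-methoxy-2-(methoxymethoxy)phenyl]-1-(3,4-dimethoxyphenyl)propan-1-one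
Conditions: Pd2(dba)3 (cat.), Xantphos (cat.), NaOt-Bu, THF, 50 °C, iodide in slight excess
Reagents that add atoms: none
Why: Palladium-catalysed α-arylation of the ketone enolate should occur at the C–I bond, because oxidative addition of zerovalent palladium to an aryl iodide is much faster than to an aryl bromide, and the hindered tertiary α-position of the product is not arylated again; the new C3 centre forms as a racemate, which is what the next step requires.

Step 4
Reactants: 5 racemic 2-[5-bromo-3-methoxy-2-(methoxymethoxy)phenyl]-1-(3,4-dimethoxyphenyl)propan-1-one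
Product: 6 (1S,2S)-2-[5-bromo-3-methoxy-2-(methoxymethoxy)phenyl]-1-(3,4-dimethoxyphenyl)propan-1-ol
Conditions: RuCl[(S,S)-TsDPEN](p-cymene) (cat.), HCO2H/Et3N (1:2), DMF, 40 °C
Reagents that add atoms: none
Why: This is a Noyori-type asymmetric transfer hydrogenation run as a dynamic kinetic resolution, in which the amine interconverts the ketone enantiomers through the enol, the (S,S)-catalyst should fix the carbinol as (1S), and the Felkin-matched (S)-ketone is reduced faster, so both centres should emerge as the like (1S,2S) isomer; any unlike isomer is removed before step 5 because it would lead there to the enantiomeric ring system.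

Step 5
Reactants: 6 (1S,2S)-2-[5-bromo-3-methoxy-2-(methoxymethoxy)phenyl]-1-(3,4-dimethoxyphenyl)propan-1-ol
Product: 8 (2S,3S)-5-bromo-2-(3,4-dimethoxyphenyl)-7-methoxy-3-methyl-2,3-dihydro-1-benzofuran, via free phenol 7 (not isolated)
Conditions: HCl (3 M in MeOH), 45 °C
Reagents that add atoms: none
Why: Acidic methanol cleaves the acetal and ionises the carbinol to a benzylic cation stabilised by the para-methoxy group, which the neighbouring phenol captures in an intramolecular SN1 etherification (cyclodehydration); C2 should be set trans to the C3 methyl group because the closure is reversible under acid and the trans ring is the more stable one, while C3 is not touched.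

Step 6
Reactants: 9 methyl (2R)-2-hydroxypropanoate (methyl (R)-lactate)
Product: 10 methyl (2R)-2-[tert-butyl(diphenyl)silyl]oxypropanoate
Conditions: TBDPSCl, imidazole, DMF, 0 °C to rt
Reagents that add atoms: tert-butyl(chloro)diphenylsilane, CC(C)(C)[Si](Cl)(c1ccccc1)c1ccccc1
Why: Imidazole-promoted silylation of the secondary hydroxyl leaves the stereocentre untouched, and the bulky, weakly coordinating tert-butyldiphenylsilyl ether is preferred to a smaller silyl group because it disfavours chelation in the later carbonyl addition.

Step 7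
Reactants: 10 methyl (2R)-2-[tert-butyl(diphenyl)silyl]oxypropanoate
Product: 11 (2R)-2-[tert-butyl(diphenyl)silyl]oxypropanal
Conditions: i-Bu2AlH, CH2Cl2, −78 °C; then aq. potassium sodium tartrate
Reagents that add atoms: none
Why: Low-temperature partial reduction of an α-silyloxy ester with the aluminium hydride is the standard way to O-silyl lactaldehydes, over-reduction being held back at −78 °C; the aldehyde is used at once so that the α-centre keeps its configuration.

Step 8
Reactants: 8 (2S,3S)-5-bromo-2-(3,4-dimethoxyphenyl)-7-methoxy-3-methyl-2,3-dihydro-1-benzofuran; 11 (2R)-2-[tert-butyl(diphenyl)silyl]oxypropanal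
Product: 13 (1S,2R)-2-[tert-butyl(diphenyl)silyl]oxy-1-[(2S,3S)-2-(3,4-dimethoxyphenyl)-7-methoxy-3-methyl-2,3-dihydro-1-benzofuran-5-yl]propan-1-ol, via aryllithium 12 (not isolated)
Conditions: n-BuLi, THF, −78 °C; then 11, −78 °C; then AcOH in THF, −78 °C
Reagents that add atoms: none
Why: Bromine–lithium exchange at C5 is faster than any deprotonation and gives the aryllithium, which adds to the aldehyde carbonyl and forms the C5–C1' bond without closing a ring. The closest known reaction type is the Felkin–Anh-controlled addition of aryl organometallic reagents to α-silyloxy aldehydes, which gives anti-configured 1,2-diol monoethers. The new C1' centre is controlled by the lactate-derived C2': in the polar Felkin–Anh transition state the C2'–OSi bond lies antiperiplanar to the incoming aryl group, which approaches along the Bürgi–Dunitz trajectory past the C2' hydrogen and not past the methyl group, so the (R)-aldehyde should give the (1'S) carbinol, the anti (erythro) arrangement. The step needs facial selectivity without chelation, which would lead to the syn isomer, and this is secured by the bulky, poorly coordinating silyl ether, by lithium as the only counter-ion in THF and by the low temperature. The distant C2 and C3 centres of the dihydrobenzofuran are not expected to influence the addition and are not touched. Adding the aldehyde to the preformed aryllithium and protonating with acetic acid at −78 °C should suppress enolisation at C2' and silyl migration between the two oxygens.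

Step 9
Reactants: 13 (1S,2R)-2-[tert-butyl(diphenyl)silyl]oxy-1-[(2S,3S)-2-(3,4-dimethoxyphenyl)-7-methoxy-3-methyl-2,3-dihydro-1-benzofuran-5-yl]propan-1-ol
Product: 14 (1S,2R)-1-[(2S,3S)-2-(3,4-dimethoxyphenyl)-7-methoxy-3-methyl-2,3-dihydro-1-benzofuran-5-yl]propane-1,2-diol
Conditions: Bu4NF, THF, 0 °C to rt
Reagents that add atoms: none
Why: Fluoride-mediated desilylation is driven by the strong Si–F bond and leaves the methyl ethers, the benzylic carbinol and the cyclic benzylic ether alone, so the anti diol should be released without change at any stereocentre.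

**Compound list**

1 | 4-bromo-2-methoxyphenol | COc1cc(Br)ccc1O | starting material
2 | 4-bromo-2-iodo-6-methoxyphenol | COc1cc(Br)cc(I)c1O | intermediate
3 | 5-bromo-1-iodo-3-methoxy-2-(methoxymethoxy)benzene | COCOc1c(I)cc(Br)cc1OC | intermediate
4 | 1-(3,4-dimethoxyphenyl)propan-1-one | CCC(=O)c1ccc(OC)c(OC)c1 | starting material
5 | racemic 2-[5-bromo-3-methoxy-2-(methoxymethoxy)phenyl]-1-(3,4-dimethoxyphenyl)propan-1-one (stereocentre left undefined in the SMILES) | COc1ccc(C(=O)C(C)c2cc(Br)cc(OC)c2OCOC)cc1OC | intermediate
6 | (1S,2S)-2-[5-bromo-3-methoxy-2-(methoxymethoxy)phenyl]-1-(3,4-dimethoxyphenyl)propan-1-ol | COc1ccc([C@@H](O)[C@@H](C)c2cc(Br)cc(OC)c2OCOC)cc1OC | intermediate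
7 | 4-bromo-2-[(1S,2S)-1-(3,4-dimethoxyphenyl)-1-hydroxypropan-2-yl]-6-methoxyphenol | COc1ccc([C@@H](O)[C@@H](C)c2cc(Br)cc(OC)c2O)cc1OC | intermediate
8 | (2S,3S)-5-bromo-2-(3,4-dimethoxyphenyl)-7-methoxy-3-methyl-2,3-dihydro-1-benzofuran | COc1ccc([C@H]2Oc3c(OC)cc(Br)cc3[C@@H]2C)cc1OC | intermediate
9 | methyl (2R)-2-hydroxypropanoate (methyl (R)-lactate) | C[C@@H](O)C(=O)OC | starting material
10 | methyl (2R)-2-[tert-butyl(diphenyl)silyl]oxypropanoate | C[C@@H](O[Si](c1ccccc1)(c1ccccc1)C(C)(C)C)C(=O)OC | intermediate
11 | (2R)-2-[tert-butyl(diphenyl)silyl]oxypropanal | C[C@@H](O[Si](c1ccccc1)(c1ccccc1)C(C)(C)C)C=O | intermediate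
12 | [(2S,3S)-2-(3,4-dimethoxyphenyl)-7-methoxy-3-methyl-2,3-dihydro-1-benzofuran-5-yl]lithium | COc1ccc([C@H]2Oc3c(OC)cc([Li])cc3[C@@H]2C)cc1OC | intermediate
13 | (1S,2R)-2-[tert-butyl(diphenyl)silyl]oxy-1-[(2S,3S)-2-(3,4-dimethoxyphenyl)-7-methoxy-3-methyl-2,3-dihydro-1-benzofuran-5-yl]propan-1-ol | COc1ccc([C@H]2Oc3c(OC)cc([C@H](O)[C@@H](C)O[Si](c4ccccc4)(c4ccccc4)C(C)(C)C)cc3[C@@H]2C)cc1OC | intermediate
14 | (1S,2R)-1-[(2S,3S)-2-(3,4-dimethoxyphenyl)-7-methoxy-3-methyl-2,3-dihydro-1-benzofuran-5-yl]propane-1,2-diol | COc1ccc([C@H]2Oc3c(OC)cc([C@H](O)[C@@H](C)O)cc3[C@@H]2C)cc1OC | target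

**Step count and risks**

Total step count: 9. Longest linear sequence: 7 steps (steps 1 to 5, then 8 and 9); the aldehyde branch has 2 steps (6 and 7).

Steps most likely to fail:

1. Step 4. Enolisation of the hindered ketone may be slower than hydride transfer, so the reduction degenerates into a simple kinetic resolution with a poor diastereomer ratio, or the electron-rich α-branched ketone may be reduced only sluggishly. The fallback gives up asymmetric catalysis at this point and sets out from 5. Reduction with NaBH4 in MeOH at 0 °C gives the stereoisomer mixture 2-[5-bromo-3-methoxy-2-(methoxymethoxy)phenyl]-1-(3,4-dimethoxyphenyl)propan-1-ol F1. The acid treatment of step 5 converts all its isomers, through the phenol mixture 4-bromo-2-[1-(3,4-dimethoxyphenyl)-1-hydroxypropan-2-yl]-6-methoxyphenol F2 (not isolated), into racemic trans-5-bromo-2-(3,4-dimethoxyphenyl)-7-methoxy-3-methyl-2,3-dihydro-1-benzofuran F3, because the carbinol configuration is erased in the cation. Preparative chromatography on a polysaccharide-based chiral stationary phase then separates the enantiomers, and the route is rejoined at 8.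

2. Step 8. Facial discrimination may be insufficient if chelated or other non-Felkin transition states compete, and the basic aryllithium may partly enolise the aldehyde. The fallback sets C1' by reduction instead of by addition; it sets out from 8 and 10. Ester 10 is converted with MeNH(OMe)·HCl and i-PrMgCl in THF at −20 °C into the Weinreb amide (2R)-2-[tert-butyl(diphenyl)silyl]oxy-N-methoxy-N-methylpropanamide F4. Aryllithium 12, made from 8 as in step 8, is acylated by F4 to give (2R)-2-[tert-butyl(diphenyl)silyl]oxy-1-[(2S,3S)-2-(3,4-dimethoxyphenyl)-7-methoxy-3-methyl-2,3-dihydro-1-benzofuran-5-yl]propan-1-one F5. Desilylation with HF·pyridine in THF gives (2R)-1-[(2S,3S)-2-(3,4-dimethoxyphenyl)-7-methoxy-3-methyl-2,3-dihydro-1-benzofuran-5-yl]-2-hydroxypropan-1-one F6. Reduction of F6 with Zn(BH4)2 in Et2O at −20 °C should pass through a five-membered zinc chelate, with hydride delivered to the face opposite the methyl group, and give the anti diol directly, so the route is rejoined at 14.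

3. Step 5. The formaldehyde equivalent released from the acetal may alkylate the electron-rich rings, and the acid strength needed for acetal cleavage may allow some loss of the C3 proton from the benzylic cation (erosion of C3 by elimination and re-protonation) or incomplete equilibration to the trans ring. The fallback separates unmasking from ring closure by carrying the phenol as a silyl ether; it sets out from 2. Silylation with i-Pr3SiOTf and 2,6-lutidine in CH2Cl2 gives (4-bromo-2-iodo-6-methoxyphenoxy)tri(propan-2-yl)silane F7. Arylation of 4 with F7 under the catalyst of step 3, with K3PO4 as the base, gives racemic 2-{5-bromo-3-methoxy-2-[tri(propan-2-yl)silyl]oxyphenyl}-1-(3,4-dimethoxyphenyl)propan-1-one F8. The transfer hydrogenation of step 4 gives (1S,2S)-2-{5-bromo-3-methoxy-2-[tri(propan-2-yl)silyl]oxyphenyl}-1-(3,4-dimethoxyphenyl)propan-1-ol F9. Bu4NF in THF at 0 °C then frees the phenol under non-acidic conditions, which rejoins the route at 7, now isolated. Ring closure to 8 is done with a catalytic amount of camphorsulfonic acid in CH2Cl2 at 0 °C, with no formaldehyde source present.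

Further compounds
F1 | step 4 | 2-[5-bromo-3-methoxy-2-(methoxymethoxy)phenyl]-1-(3,4-dimethoxyphenyl)propan-1-ol, mixture of all stereoisomers | COc1ccc(C(O)C(C)c2cc(Br)cc(OC)c2OCOC)cc1OC
F2 | step 4 | 4-bromo-2-[1-(3,4-dimethoxyphenyl)-1-hydroxypropan-2-yl]-6-methoxyphenol, mixture of all stereoisomers | COc1ccc(C(O)C(C)c2cc(Br)cc(OC)c2O)cc1OC
F3 | step 4 | racemic trans-5-bromo-2-(3,4-dimethoxyphenyl)-7-methoxy-3-methyl-2,3-dihydro-1-benzofuran, (2S,3S) and (2R,3R) enantiomers | COc1ccc([C@H]2Oc3c(OC)cc(Br)cc3[C@@H]2C)cc1OC.COc1ccc([C@@H]2Oc3c(OC)cc(Br)cc3[C@H]2C)cc1OC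
F4 | step 8 | (2R)-2-[tert-butyl(diphenyl)silyl]oxy-N-methoxy-N-methylpropanamide | C[C@@H](O[Si](c1ccccc1)(c1ccccc1)C(C)(C)C)C(=O)N(C)OC
F5 | step 8 | (2R)-2-[tert-butyl(diphenyl)silyl]oxy-1-[(2S,3S)-2-(3,4-dimethoxyphenyl)-7-methoxy-3-methyl-2,3-dihydro-1-benzofuran-5-yl]propan-1-one | COc1ccc([C@H]2Oc3c(OC)cc(C(=O)[C@@H](C)O[Si](c4ccccc4)(c4ccccc4)C(C)(C)C)cc3[C@@H]2C)cc1OC
F6 | step 8 | (2R)-1-[(2S,3S)-2-(3,4-dimethoxyphenyl)-7-methoxy-3-methyl-2,3-dihydro-1-benzofuran-5-yl]-2-hydroxypropan-1-one | COc1ccc([C@H]2Oc3c(OC)cc(C(=O)[C@@H](C)O)cc3[C@@H]2C)cc1OC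
F7 | step 5 | (4-bromo-2-iodo-6-methoxyphenoxy)tri(propan-2-yl)silane | COc1cc(Br)cc(I)c1O[Si](C(C)C)(C(C)C)C(C)C
F8 | step 5 | racemic 2-{5-bromo-3-methoxy-2-[tri(propan-2-yl)silyl]oxyphenyl}-1-(3,4-dimethoxyphenyl)propan-1-one | COc1ccc(C(=O)C(C)c2cc(Br)cc(OC)c2O[Si](C(C)C)(C(C)C)C(C)C)cc1OC
F9 | step 5 | (1S,2S)-2-{5-bromo-3-methoxy-2-[tri(propan-2-yl)silyl]oxyphenyl}-1-(3,4-dimethoxyphenyl)propan-1-ol | COc1ccc([C@@H](O)[C@@H](C)c2cc(Br)cc(OC)c2O[Si](C(C)C)(C(C)C)C(C)C)cc1OC
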